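The data were computed with made-up constants; scatter was added.

From 12.0 min on, the delta run stands still. Its isomer of the product reads 4.5 %, 3.4 % and 4.1 %, which I take as level, given a scatter of 0.5 percentage points.

- delta: substrate 2.8 M; run made earlier
- flask: substrate 2.0 M; time 40 min

delta run (percent of the substrate charged)

| time / min | isomer of the product / % | target / % |
|---|---|---|
| 3.00 | 10.8 | 85.1 |
| 6.00 | 5.4 | 93.5 |
| 12.0 | 4.5 | 94.1 |
| 20.0 | 3.4 | 94.9 |
| 40.0 | 4.1 | 94.2 |

(standard deviation of a reading: 0.5 percentage points)

- what is said of target includes crystals
- crystals is a solid; its amount is given per volume of the solution
- what was read earlier has a scatter of 0.5 percentage points, one standard deviation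
- steps that have been proposed: substrate -> intermediate; intermediate <-> target; intermediate <-> isomer of the product; crystals <-> target

* ratio of isomer of the product to target at 8.0 s
* ratio of isomer of the product to target at 40 min
* which of isomer of the product and target there is more of at 40 min

Target is read with its crystals, so I assume solid stands in the delta run and the solution above it no longer depends on the charge. Concentrations then stay, not percentages; I call this late state thermodynamic control. The mean isomer reading is 4.00 % of 2.8 M, which gives 0.112 M. This is the plateau concentration, c(isomer of the product) in a solution standing over crystals. The mean target reading is 94.4 %, so the part of the delta charge that is not target comes to 0.157 M, and I freeze that too.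

Now I divide by the flask's charge of 2.0 M. Isomer is 5.60 %, and target is 92.2 %, far more than the isomer. My ratio at 40 min is 0.0608.

The weak link is 8.0 s, far earlier than the first reading, where no plateau can be assumed. So I reforge it from the delta run. Substrate is what is charged, so a fall read at later times cannot be run back to the start. The delta ratio of isomer to target reads 0.127 at 3.00 min and 0.0578 at 6.00 min, so it is falling. I therefore commit to no figure at 8.0 s. I expect a ratio above 0.127, and that is an expectation, not a bound.

The forecast gives 0.4 at 8.0 s and 0.062 at 40 min with target ahead, holding that “isomer concentration should also be fixed, not its percentage”.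

The flask gives 0.609 at 8.0 s and 0.0607 at 40 min, with target ahead: 91.8 % against 5.57 % of isomer.

    substrate → intermediate (k = 0.0229 /s)
    intermediate ⇌ target (K = 1.30, k = 0.0842 /s)
    intermediate ⇌ isomer of the product (K = 2.10, k = 0.0456 /s)
    crystals ⇌ target, rate k4*(cs4 - [target]) while solid is left; crystals form when [target] > cs4 (solubility = 0.0690 M, k = 1.41 /s)

In the flask, c(isomer of the product) is 0.111 M at 40 min, beside my plateau of 0.112 M. I carry the plateau to the neighbouring flask, charged with 1.2 M of substrate, time and all else held. There 0.112 M is 9.33 % of the charge, and 0.157 M leaves 86.9 % as target, so I reckon a ratio of 0.107. That neighbouring flask gives 0.108, with 9.29 % isomer and 86.3 % target at 40.0 min.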